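**Retrosynthetic overview**
1. Target 16 comes from protected flavanone 15 by one global hydrogenolysis; the C4 ketone comes from C4–H oxidation of (2S)-flavan 13, so C2 never sits β to a carbonyl before the last two steps.
2. Ring C of 13 is opened across C3–C4 and O1–C2 to the ortho-quinone methide 12 (ring A, released from salicyl alcohol 3) and the ring-B styrene 11, joined under a chiral phosphoric acid.
3. Feature used: ring A is a phloroglucinol whose O5, O7 and O1 (on C8a) stabilise a methide at C4, and ring B carries O4' para to the vinyl-bearing C1', held coplanar by a 3',4'-diphenylmethylene ketal.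
4. Styrene 11 comes from aldehyde 10 by Wittig methylenation; 10 comes from Suzuki coupling (C5'–C8'' bond) of 8-iodo-tri-O-benzylapigenin 6 with ring-B boronate 9.
5. Ring order: rings A and B and the flavone rings are bought; only ring C of the flavanone is built (step 9).

Key step: step 9

Remark on numbering: flavanone atoms are C2–C8a, its ring B is C1'–C6', and flavone atoms carry a double prime (C8'').
Remark on protection: ring B is carried as the 3',4'-O-diphenylmethylene ketal, not as two benzyl ethers. A benzyloxy group on C4' flanked by O3' and the C5' aryl group would twist out of the ring plane and lose its donation to the vinyl group. The ketal leaves in the same final hydrogenolysis.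
Assumption: step 9 is written for the catalyst antipode that gives the (2S)-flavan; the sense of induction is not established for this substrate class.
Assumption: the tri-ortho-substituted C5'–C8'' axis is left unassigned, as in the target; protected intermediates may appear as rotamers.

**Route**

Step 1
Reactants: 1 2,4,6-trihydroxybenzaldehyde
Product: 2 4,6-bis(benzyloxy)-2-hydroxybenzaldehyde
Conditions: BnBr (2.05 equiv), K2CO3, DMF, 0 °C→rt
Reagents that add atoms: benzyl bromide, BrCc1ccccc1
Why: Williamson ether synthesis in which the para hydroxyl and one ortho hydroxyl are alkylated, while the last ortho hydroxyl is held in a hydrogen bond to the formyl oxygen and should stay free.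

Step 2
Reactants: 2 4,6-bis(benzyloxy)-2-hydroxybenzaldehyde
Product: 3 3,5-bis(benzyloxy)-2-(hydroxymethyl)phenol
Conditions: NaBH4, THF/MeOH, 0 °C; pH 7 work-up, used fresh
Reagents that add atoms: none
Why: Borohydride reduction of an aryl aldehyde, with a neutral work-up because the electron-rich salicyl alcohol ionises readily under acid.

Step 3
Reactants: 4 apigenin
Product: 5 5,7-bis(benzyloxy)-2-[4-(benzyloxy)phenyl]-4H-chromen-4-one (tri-O-benzylapigenin)
Conditions: BnBr (4 equiv), K2CO3, DMF, 80 °C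
Reagents that add atoms: benzyl bromide, BrCc1ccccc1
Why: Williamson ether synthesis in which heat and excess reagent force the chelated 5-hydroxyl, whose alkylation later steers iodination to C8.

Step 4
Reactants: 5 tri-O-benzylapigenin
Product: 6 5,7-bis(benzyloxy)-2-[4-(benzyloxy)phenyl]-8-iodo-4H-chromen-4-one
Conditions: N-iodosuccinimide, TFA (cat.), CH2Cl2/MeCN, 0 °C→rt
Reagents that add atoms: N-iodosuccinimide, O=C1CCC(=O)N1I
Why: Electrophilic aromatic iodination of the most activated ring, where C8 (ortho to O7 and O1, para to O5) is favoured in 5-O-alkylated flavones over C6, which is flanked by two benzyloxy groups.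

Step 5
Reactants: 7 3-bromo-4,5-dihydroxybenzaldehyde
Product: 8 7-bromo-2,2-diphenyl-1,3-benzodioxole-5-carbaldehyde
Conditions: Ph2CCl2, Ph2O, 175 °C
Reagents that add atoms: dichlorodiphenylmethane, ClC(Cl)(c1ccccc1)c1ccccc1
Why: Catechol ketalisation by two successive substitutions at the dichloride carbon with loss of HCl, which leaves the aldehyde and the aryl bromide untouched.

Step 6
Reactants: 8 7-bromo-2,2-diphenyl-1,3-benzodioxole-5-carbaldehyde
Product: 9 2,2-diphenyl-7-(4,4,5,5-tetramethyl-1,3,2-dioxaborolan-2-yl)-1,3-benzodioxole-5-carbaldehyde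
Conditions: B2pin2, Pd(dppf)Cl2 (3 mol%), KOAc, dioxane, 90 °C
Reagents that add atoms: bis(pinacolato)diboron, CC1(C)OB(OC1(C)C)B1OC(C)(C)C(C)(C)O1
Why: Miyaura borylation of an aryl bromide, in which the weak base KOAc suppresses homocoupling and the aldehyde is tolerated.

Step 7
Reactants: 6 8-iodo-tri-O-benzylapigenin; 9 ring-B pinacol boronate
Product: 10 7-{5,7-bis(benzyloxy)-2-[4-(benzyloxy)phenyl]-4-oxo-4H-chromen-8-yl}-2,2-diphenyl-1,3-benzodioxole-5-carbaldehyde (biaryl aldehyde)
Conditions: Pd(OAc)2 (5 mol%), SPhos (10 mol%), K3PO4, toluene/H2O (10:1), 90 °C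
Reagents that add atoms: none
Why: Suzuki–Miyaura coupling in which the bulky electron-rich biaryl phosphine handles the di-ortho-substituted iodide and the tied-back dioxole oxygen keeps the boronate side small, forming the C5'–C8'' bond.

Step 8
Reactants: 10 biaryl aldehyde
Product: 11 5,7-bis(benzyloxy)-2-[4-(benzyloxy)phenyl]-8-(6-ethenyl-2,2-diphenyl-1,3-benzodioxol-4-yl)-4H-chromen-4-one (ring-B styrene)
Conditions: Ph3PCH3Br, KOtBu, THF, 0 °C; then 10, −78→0 °C
Reagents that add atoms: methyltriphenylphosphonium bromide, C[P+](c1ccccc1)(c1ccccc1)c1ccccc1.[Br-]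
Why: Wittig methylenation, in which the non-stabilised ylide adds to the aldehyde far faster than to the vinylogous-ester carbonyl of the flavone at low temperature.

Step 9
Reactants: 3 3,5-bis(benzyloxy)-2-(hydroxymethyl)phenol; 11 ring-B styrene
Product: 13 (2S)-flavan 5,7-bis(benzyloxy)-2-[4-(benzyloxy)phenyl]-8-{6-[(2S)-5,7-bis(benzyloxy)-3,4-dihydro-2H-chromen-2-yl]-2,2-diphenyl-1,3-benzodioxol-4-yl}-4H-chromen-4-one, via ortho-quinone methide 12 (not isolated)
Conditions: TRIP [3,3'-bis(2,4,6-triisopropylphenyl)-BINOL hydrogen phosphate] (10 mol%, enantiomer giving the (2S)-flavan), 5 Å MS, toluene, 0 °C→rt; 3 (1.5 equiv) added slowly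
Reagents that add atoms: none
Why: Proposed new method: the chiral phosphoric acid dehydrates 3 to the ortho-quinone methide 12 and stays hydrogen-bonded to its carbonyl oxygen, the CH2 terminus of the styrene attacks the methide carbon (C3–C4) and the oxygen closes on the developing benzylic carbon (O1–C2) in an asynchronous inverse-electron-demand hetero-Diels–Alder reaction. The closest known reaction type is the chiral-phosphoric-acid-catalysed [4+2] cycloaddition of in situ ortho-quinone methides with styrenes to 2-arylchromans, which relies on methides substituted at the methide carbon and on styrenes bearing a hydrogen-bond donor; a 4-unsubstituted methide with a donor-free styrene is new. Ring C closes as a six-membered ring by this [4+2] cycloaddition (if the reaction is stepwise, by 6-endo capture of the C2 benzylic cation by the phenoxide oxygen). The C2 stereocentre is set by catalyst control: the phosphate bound to the methide oxygen shields one face of the heterodiene with its 3,3'-aryl groups, so the styrene should approach with one enantioface to give (2S). The step needs regioselectivity, which follows from polarity (nucleophilic styrene CH2 to electrophilic methide CH2, giving the 2-aryl chroman), chemoselectivity over C-alkylation of ring A by the methide, which is helped by slow addition of 3 and by the coplanar O4' donor of the dioxole, and enantioface selectivity, which rests on the catalyst alone.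

Step 10
Reactants: 13 (2S)-flavan
Product: 14 (2S)-flavan-4-ol, the 4-hydroxy derivative of 13 (mixture of C4 epimers)
Conditions: DDQ (1.5 equiv), CH2Cl2/H2O (10:1), 0 °C→rt
Reagents that add atoms: water, O
Why: DDQ benzylic oxidation (hydride abstraction) at C4, a known reaction of benzyl-protected 5,7-dioxygenated flavans, in which the cation stabilised by O5, O7 and O1 is trapped by water; C2 is untouched and the new C4 centre is removed in step 11.

Step 11
Reactants: 14 (2S)-flavan-4-ol
Product: 15 protected (2S)-flavanone, the 4-oxo derivative of 13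
Conditions: Dess–Martin periodinane, pyridine, CH2Cl2, 0 °C→rt
Reagents that add atoms: none
Why: Dess–Martin oxidation of a secondary benzylic alcohol under pyridine buffer, conditions that neither ionise C4 nor open the new flavanone to the chalcone, so C2 should stay (S).

Step 12
Reactants: 15 protected (2S)-flavanone
Product: 16 target, (2S)-2-{3-[5,7-dihydroxy-2-(4-hydroxyphenyl)-4-oxo-4H-chromen-8-yl]-4,5-dihydroxyphenyl}-5,7-dihydroxy-2,3-dihydro-4H-chromen-4-one
Conditions: H2 (1 atm), Pd/C (10%), THF/MeOH (1:1), rt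
Reagents that add atoms: none
Why: Catalytic hydrogenolysis of the five aryl benzyl ethers and of the diphenylmethylene ketal under neutral conditions, which should not epimerise C2 by retro-oxa-Michael opening.

**Compound list**
1 | 2,4,6-trihydroxybenzaldehyde | O=Cc1c(O)cc(O)cc1O | starting material
2 | 4,6-bis(benzyloxy)-2-hydroxybenzaldehyde | O=Cc1c(O)cc(OCc2ccccc2)cc1OCc1ccccc1 | intermediate
3 | 3,5-bis(benzyloxy)-2-(hydroxymethyl)phenol | OCc1c(O)cc(OCc2ccccc2)cc1OCc1ccccc1 | intermediate
4 | apigenin | O=c1cc(-c2ccc(O)cc2)oc2cc(O)cc(O)c12 | starting material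
5 | 5,7-bis(benzyloxy)-2-[4-(benzyloxy)phenyl]-4H-chromen-4-one | O=c1cc(-c2ccc(OCc3ccccc3)cc2)oc2cc(OCc3ccccc3)cc(OCc3ccccc3)c12 | intermediate
6 | 5,7-bis(benzyloxy)-2-[4-(benzyloxy)phenyl]-8-iodo-4H-chromen-4-one | O=c1cc(-c2ccc(OCc3ccccc3)cc2)oc2c(I)c(OCc3ccccc3)cc(OCc3ccccc3)c12 | intermediate
7 | 3-bromo-4,5-dihydroxybenzaldehyde | O=Cc1cc(O)c(O)c(Br)c1 | starting material
8 | 7-bromo-2,2-diphenyl-1,3-benzodioxole-5-carbaldehyde | O=Cc1cc(Br)c2OC(c3ccccc3)(c3ccccc3)Oc2c1 | intermediate
9 | 2,2-diphenyl-7-(4,4,5,5-tetramethyl-1,3,2-dioxaborolan-2-yl)-1,3-benzodioxole-5-carbaldehyde | O=Cc1cc(B2OC(C)(C)C(C)(C)O2)c2OC(c3ccccc3)(c3ccccc3)Oc2c1 | intermediate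
10 | 7-{5,7-bis(benzyloxy)-2-[4-(benzyloxy)phenyl]-4-oxo-4H-chromen-8-yl}-2,2-diphenyl-1,3-benzodioxole-5-carbaldehyde | O=Cc1cc(-c2c(OCc3ccccc3)cc(OCc3ccccc3)c3c(=O)cc(-c4ccc(OCc5ccccc5)cc4)oc23)c2OC(c3ccccc3)(c3ccccc3)Oc2c1 | intermediate
11 | 5,7-bis(benzyloxy)-2-[4-(benzyloxy)phenyl]-8-(6-ethenyl-2,2-diphenyl-1,3-benzodioxol-4-yl)-4H-chromen-4-one | C=Cc1cc(-c2c(OCc3ccccc3)cc(OCc3ccccc3)c3c(=O)cc(-c4ccc(OCc5ccccc5)cc4)oc23)c2OC(c3ccccc3)(c3ccccc3)Oc2c1 | intermediate
12 | 3,5-bis(benzyloxy)-6-methylidenecyclohexa-2,4-dien-1-one (ortho-quinone methide) | C=C1C(=O)C=C(OCc2ccccc2)C=C1OCc1ccccc1 | intermediate (not isolated)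
13 | 5,7-bis(benzyloxy)-2-[4-(benzyloxy)phenyl]-8-{6-[(2S)-5,7-bis(benzyloxy)-3,4-dihydro-2H-chromen-2-yl]-2,2-diphenyl-1,3-benzodioxol-4-yl}-4H-chromen-4-one | C1C[C@@H](c2cc3OC(c4ccccc4)(c4ccccc4)Oc3c(-c3c(OCc4ccccc4)cc(OCc4ccccc4)c4c(=O)cc(-c5ccc(OCc6ccccc6)cc5)oc34)c2)Oc2cc(OCc3ccccc3)cc(OCc3ccccc3)c21 | intermediate
14 | 5,7-bis(benzyloxy)-2-[4-(benzyloxy)phenyl]-8-{6-[(2S)-5,7-bis(benzyloxy)-4-hydroxy-3,4-dihydro-2H-chromen-2-yl]-2,2-diphenyl-1,3-benzodioxol-4-yl}-4H-chromen-4-one (C4 epimers) | OC1C[C@@H](c2cc3OC(c4ccccc4)(c4ccccc4)Oc3c(-c3c(OCc4ccccc4)cc(OCc4ccccc4)c4c(=O)cc(-c5ccc(OCc6ccccc6)cc5)oc34)c2)Oc2cc(OCc3ccccc3)cc(OCc3ccccc3)c21 | intermediate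
15 | 5,7-bis(benzyloxy)-2-[4-(benzyloxy)phenyl]-8-{6-[(2S)-5,7-bis(benzyloxy)-4-oxo-3,4-dihydro-2H-chromen-2-yl]-2,2-diphenyl-1,3-benzodioxol-4-yl}-4H-chromen-4-one | O=C1C[C@@H](c2cc3OC(c4ccccc4)(c4ccccc4)Oc3c(-c3c(OCc4ccccc4)cc(OCc4ccccc4)c4c(=O)cc(-c5ccc(OCc6ccccc6)cc5)oc34)c2)Oc2cc(OCc3ccccc3)cc(OCc3ccccc3)c21 | intermediate
16 | (2S)-2-{3-[5,7-dihydroxy-2-(4-hydroxyphenyl)-4-oxo-4H-chromen-8-yl]-4,5-dihydroxyphenyl}-5,7-dihydroxy-2,3-dihydro-4H-chromen-4-one (CNP0204144.1) | O=C1C[C@@H](c2cc(O)c(O)c(-c3c(O)cc(O)c4c(=O)cc(-c5ccc(O)cc5)oc34)c2)Oc2cc(O)cc(O)c21 | target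

**Step count**
Total: 12 steps. Longest linear sequence: 8 steps (steps 3, 4, 7, 8, 9, 10, 11, 12 from apigenin; equally steps 5, 6, 7, 8, 9, 10, 11, 12 from 7).

**Steps most likely to fail**

Step 9 (proposed new method). Enantioface discrimination may be poor because the styrene offers the catalyst no second binding point. The methide may also alkylate the free ring-A carbons of 3 or of 13 instead of adding to the styrene, and the basic flavone carbonyl may hold back the acid. The fallback uses known chemistry, sets out from styrene 11 and aldehyde 2, and comes back at 13. Tsuji–Wacker oxidation of 11 (PdCl2, CuCl, O2, DMF/H2O) should give the aryl methyl ketone F1. Claisen–Schmidt condensation of it with aldehyde 2 (KOH, EtOH/THF, rt) should give the (E)-enone F2. Hydrogenation of the enone double bond with (Ph3P)3RhCl and H2, which spares benzyl ethers and the flavone, should give the saturated ketone F3. Corey–Bakshi–Shibata reduction with the (S)-Me-CBS oxazaborolidine and excess BH3·SMe2 should give the (R)-carbinol F4. Mitsunobu etherification (PPh3, DIAD, THF, 0 °C) then closes O1–C2 with inversion to the (2S)-flavan 13.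

Step 10. Hydride abstraction may take place at C2 or at a benzyl ether CH2 instead of C4, and the C4 cation may lose a C3 proton to a flav-3-ene that is oxidised further. The fallback sets out from 13 and comes back at 14. Acetoxylation with Pb(OAc)4 in benzene/AcOH at 50 °C, a known C4 oxidation of flavans, should give the 4-acetoxyflavan F5. Hydrolysis of it with LiOH in THF/H2O gives the 4-ol 14, whether by acyl cleavage or by solvolysis.

Step 12. Hydrogenolysis may also cleave the benzylic C2–O1 bond of the flavanone, partly saturate the flavone C2''=C3'' bond, or stop before the ketal is removed. The fallback sets out from 15 and gives 16 directly: Lewis-acid dealkylation with BCl3 and pentamethylbenzene as cation scavenger in CH2Cl2 at −78 °C, then aqueous work-up. It makes no new compound (F0).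

Further compounds
F1 | step 9 | 8-(6-acetyl-2,2-diphenyl-1,3-benzodioxol-4-yl)-5,7-bis(benzyloxy)-2-[4-(benzyloxy)phenyl]-4H-chromen-4-one | CC(=O)c1cc(-c2c(OCc3ccccc3)cc(OCc3ccccc3)c3c(=O)cc(-c4ccc(OCc5ccccc5)cc4)oc23)c2OC(c3ccccc3)(c3ccccc3)Oc2c1
F2 | step 9 | (E)-enone, 8-{6-[(2E)-3-(2,4-bis(benzyloxy)-6-hydroxyphenyl)prop-2-enoyl]-2,2-diphenyl-1,3-benzodioxol-4-yl}-5,7-bis(benzyloxy)-2-[4-(benzyloxy)phenyl]-4H-chromen-4-one | O=C(/C=C/c1c(O)cc(OCc2ccccc2)cc1OCc1ccccc1)c1cc(-c2c(OCc3ccccc3)cc(OCc3ccccc3)c3c(=O)cc(-c4ccc(OCc5ccccc5)cc4)oc23)c2OC(c3ccccc3)(c3ccccc3)Oc2c1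
F3 | step 9 | saturated ketone, 8-{6-[3-(2,4-bis(benzyloxy)-6-hydroxyphenyl)propanoyl]-2,2-diphenyl-1,3-benzodioxol-4-yl}-5,7-bis(benzyloxy)-2-[4-(benzyloxy)phenyl]-4H-chromen-4-one | O=C(CCc1c(O)cc(OCc2ccccc2)cc1OCc1ccccc1)c1cc(-c2c(OCc3ccccc3)cc(OCc3ccccc3)c3c(=O)cc(-c4ccc(OCc5ccccc5)cc4)oc23)c2OC(c3ccccc3)(c3ccccc3)Oc2c1
F4 | step 9 | (R)-carbinol, 8-{6-[(1R)-3-(2,4-bis(benzyloxy)-6-hydroxyphenyl)-1-hydroxypropyl]-2,2-diphenyl-1,3-benzodioxol-4-yl}-5,7-bis(benzyloxy)-2-[4-(benzyloxy)phenyl]-4H-chromen-4-one | O[C@H](CCc1c(O)cc(OCc2ccccc2)cc1OCc1ccccc1)c1cc(-c2c(OCc3ccccc3)cc(OCc3ccccc3)c3c(=O)cc(-c4ccc(OCc5ccccc5)cc4)oc23)c2OC(c3ccccc3)(c3ccccc3)Oc2c1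
F5 | step 10 | 4-acetoxyflavan, the C4 acetate of 14 (C4 epimers) | CC(=O)OC1C[C@@H](c2cc3OC(c4ccccc4)(c4ccccc4)Oc3c(-c3c(OCc4ccccc4)cc(OCc4ccccc4)c4c(=O)cc(-c5ccc(OCc6ccccc6)cc5)oc34)c2)Oc2cc(OCc3ccccc3)cc(OCc3ccccc3)c21
F0 | step 12 | none | none
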